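**Plan**

- Retrosynthesis (chromone numbering): ring A is de-aromatised and given back an allyl ester on C4a. Cutting C4a–C5 and C8–C8a then leaves 2,3-dimethoxybuta-1,3-diene and a ring C pyranone ester that already carries ring B.
- The feature that allows this is ring A itself: methoxy groups on C6 and C7, hydrogens on C5 and C8, and the C4a–C8a bond shared with ring C. That is exactly what a 2,3-dimethoxybutadiene leaves on the ester-bearing C=C of a 4-pyranone.
- The pyranone is cut at C2 and C8a (two one-carbon units from an amide acetal, O1 from water) and at C4–C4a (arylacetic acid plus Meldrum's acid, opened with allyl alcohol).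
- Forward: ring B is bought, the keto ester chain is assembled (steps 1–2), ring C is closed (step 3), ring A is added by cycloaddition (step 4) and aromatised by palladium-mediated loss of the ester and quinone dehydrogenation (steps 5–6).
- Stereochemistry: the target has none. C4a and C8a of the cycloadduct arise cis and racemic by suprafacial addition and are erased in steps 5 and 6.

Key step: step 4

Assumption: diene 8 is taken as a purchasable reagent, distilled before use; all chiral intermediates are racemic, which is immaterial because the target has no stereocentre.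

**Step 1**
Reactants: 1 2,3,4-trimethoxyphenylacetic acid; 2 Meldrum's acid
Product: 3 5-[1-hydroxy-2-(2,3,4-trimethoxyphenyl)ethylidene]-2,2-dimethyl-1,3-dioxane-4,6-dione
Conditions: DCC (1.1 equiv), DMAP (1.2 equiv), CH2Cl2, 0 °C to rt; filter, wash with cold aq. KHSO4
Reagents that add atoms: none
Why: Carbodiimide-mediated C-acylation of Meldrum's acid, in which the activated acid is intercepted by the highly acidic methylene of 2 and the product is held as its enol, which should prevent a second acylation.

**Step 2**
Reactants: 3 5-[1-hydroxy-2-(2,3,4-trimethoxyphenyl)ethylidene]-2,2-dimethyl-1,3-dioxane-4,6-dione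
Product: 4 prop-2-enyl 3-oxo-4-(2,3,4-trimethoxyphenyl)butanoate
Conditions: allyl alcohol (3 equiv), PhMe, 100 °C
Reagents that add atoms: allyl alcohol (prop-2-en-1-ol), C=CCO
Why: Thermolysis of an acyl Meldrum's acid, which should lose acetone and carbon dioxide to an acylketene that allyl alcohol traps as the β-keto ester (Meldrum's acid route to β-keto esters).

**Step 3**
Reactants: 4 prop-2-enyl 3-oxo-4-(2,3,4-trimethoxyphenyl)butanoate; 5 N,N-dimethylformamide dimethyl acetal
Product: 7 prop-2-enyl 4-oxo-5-(2,3,4-trimethoxyphenyl)-4H-pyran-3-carboxylate, via bis-enaminone 6 (not isolated)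
Conditions: 5 (3 equiv), PhMe, 100 °C; concentrate; then 1 M aq. HCl, THF, rt
Reagents that add atoms: water, O
Why: Aminomethylenation of both methylene groups flanking the ketone (enaminone formation), then acid hydrolysis of one enamine to a hydroxymethylene group whose oxygen adds to the other enaminone and expels dimethylamine, the established way from ketones with two active methylene groups to 3,5-disubstituted 4-pyranones.

**Step 4**
Reactants: 7 prop-2-enyl 4-oxo-5-(2,3,4-trimethoxyphenyl)-4H-pyran-3-carboxylate; 8 2,3-dimethoxybuta-1,3-diene
Product: 9 prop-2-enyl cis-6,7-dimethoxy-4-oxo-3-(2,3,4-trimethoxyphenyl)-4a,5,8,8a-tetrahydro-4H-chromene-4a-carboxylate (racemic; ester on C4a and hydrogen on C8a cis)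
Conditions: 8 (3 equiv), ZnCl2 (0.3 equiv), CH2Cl2, 0 °C to rt; Et3N, aq. NaHCO3 work-up; Et3N-deactivated silica
Reagents that add atoms: none
Why: Proposed new method: a normal-demand [4+2] cycloaddition (Diels–Alder reaction) in which the s-cis diene 8, raised in energy by its two methoxy groups, adds across the C2=C3 bond of pyranone 7, whose acceptor orbital is lowered by the ketone and the ester together and further by chelation of these two carbonyl oxygens to ZnCl2 (a concerted asynchronous path, or conjugate addition at C2 followed at once by closure of the zinc enolate at C3 onto the methoxyallyl cation, leads to the same adduct). The closest known reaction type is the Diels–Alder addition of electron-rich dienes to 3-alkoxycarbonyl- and 3-formylchromones; a monocyclic 5-aryl-4-pyranone-3-carboxylate has not been used in this way with this diene. Ring A closes as a six-membered carbocycle by intermolecular [4+2] annulation, pyranone C3 and C2 becoming C4a and C8a and the diene termini C5 and C8. The stereocentres C4a and C8a are set relative to each other by suprafacial addition to the dienophile, so the ester and H-8a, cis on the double bond, stay cis and the ring fusion is cis; the adduct is racemic and both centres vanish on aromatisation. The step needs site selectivity between the two ring double bonds, secured by the ester (C2=C3 is doubly activated and chelated, C5=C6 carries the aryl group and one acceptor only), and periselectivity over a hetero-cycloaddition of the oxadiene of 7 with one enol ether bond of 8, expected because the conjugated s-cis diene reacts faster as the four-electron partner. The symmetric diene leaves no regiochemical question.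

**Step 5**
Reactants: 9 prop-2-enyl cis-6,7-dimethoxy-4-oxo-3-(2,3,4-trimethoxyphenyl)-4a,5,8,8a-tetrahydro-4H-chromene-4a-carboxylate
Product: 10 6,7-dimethoxy-3-(2,3,4-trimethoxyphenyl)-5,8-dihydro-4H-chromen-4-one
Conditions: Pd(OAc)2 (10 mol %), 1,2-bis(diphenylphosphino)ethane (12 mol %), MeCN, 80 °C
Reagents that add atoms: none
Why: Palladium-catalysed decarboxylative dehydrogenation of an allyl β-keto ester (the dehydrogenation branch of Tsuji–Trost allyl ester chemistry), in which zerovalent palladium formed in the flask ionises the allyl ester, the carboxylate loses carbon dioxide, and the π-allylpalladium enolate undergoes β-hydride elimination towards C8a to restore the conjugated pyranone while propene leaves by reductive elimination; an isomer with a C4a=C5 bond, should it form, would converge in step 6.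

**Step 6**
Reactants: 10 6,7-dimethoxy-3-(2,3,4-trimethoxyphenyl)-5,8-dihydro-4H-chromen-4-one
Product: 11 6,7,2',3',4'-pentamethoxyisoflavone
Conditions: DDQ (1.1 equiv), solid NaHCO3, PhMe, 0 °C to rt
Reagents that add atoms: none
Why: Quinone dehydrogenation, in which DDQ should abstract hydride from a doubly allylic CH2 of the 1,4-cyclohexadiene to give a methoxy-stabilised cyclohexadienyl cation that loses a proton, the gain of aromaticity driving the step.

**Compound list**

1 | 2,3,4-trimethoxyphenylacetic acid | OC(=O)Cc1ccc(OC)c(OC)c1OC | starting material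
2 | Meldrum's acid (2,2-dimethyl-1,3-dioxane-4,6-dione) | CC1(C)OC(=O)CC(=O)O1 | starting material
3 | 5-[1-hydroxy-2-(2,3,4-trimethoxyphenyl)ethylidene]-2,2-dimethyl-1,3-dioxane-4,6-dione (acyl Meldrum's acid, enol form) | COc1ccc(CC(O)=C2C(=O)OC(C)(C)OC2=O)c(OC)c1OC | intermediate
4 | prop-2-enyl 3-oxo-4-(2,3,4-trimethoxyphenyl)butanoate | C=CCOC(=O)CC(=O)Cc1ccc(OC)c(OC)c1OC | intermediate
5 | N,N-dimethylformamide dimethyl acetal | COC(OC)N(C)C | starting material
6 | prop-2-enyl 5-(dimethylamino)-2-[(dimethylamino)methylidene]-3-oxo-4-(2,3,4-trimethoxyphenyl)pent-4-enoate (bis-enaminone, double-bond geometry not defined) | C=CCOC(=O)C(=CN(C)C)C(=O)C(=CN(C)C)c1ccc(OC)c(OC)c1OC | intermediate (not isolated)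
7 | prop-2-enyl 4-oxo-5-(2,3,4-trimethoxyphenyl)-4H-pyran-3-carboxylate | C=CCOC(=O)C1=COC=C(c2ccc(OC)c(OC)c2OC)C1=O | intermediate
8 | 2,3-dimethoxybuta-1,3-diene | COC(=C)C(=C)OC | starting material
9 | prop-2-enyl cis-6,7-dimethoxy-4-oxo-3-(2,3,4-trimethoxyphenyl)-4a,5,8,8a-tetrahydro-4H-chromene-4a-carboxylate (racemic, one enantiomer drawn) | C=CCOC(=O)[C@]12CC(OC)=C(OC)C[C@H]1OC=C(c1ccc(OC)c(OC)c1OC)C2=O | intermediate
10 | 6,7-dimethoxy-3-(2,3,4-trimethoxyphenyl)-5,8-dihydro-4H-chromen-4-one | COC1=C(OC)CC2=C(C1)C(=O)C(c1ccc(OC)c(OC)c1OC)=CO2 | intermediate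
11 | 6,7,2',3',4'-pentamethoxyisoflavone | COc1cc2occ(-c3ccc(OC)c(OC)c3OC)c(=O)c2cc1OC | target

**Count**

Total steps: 6. Longest linear sequence: 6 steps (1 to 11).

**Steps most likely to fail**

Step 4. The push–pull C2=C3 bond of 7 may be too poor a dienophile, the zinc salt may consume the enol ether diene by oligomerisation, or the diene may add through one enol ether bond in a hetero-cycloaddition. The fallback gives up the ring A annulation and uses the classical deoxybenzoin route to isoflavones, setting out from 1 and coming back at 11. Friedel–Crafts acylation of 3,4-dimethoxyphenol with acid 1 in BF3·OEt2 at 85 °C should take place ortho to the hydroxyl group and give 1-(2-hydroxy-4,5-dimethoxyphenyl)-2-(2,3,4-trimethoxyphenyl)ethan-1-one F1. Heating F1 with acetal 5 in PhMe should form 3-(dimethylamino)-1-(2-hydroxy-4,5-dimethoxyphenyl)-2-(2,3,4-trimethoxyphenyl)prop-2-en-1-one F2 in the flask. Its phenol oxygen should then add to the enaminone and expel dimethylamine to close ring C, giving 11.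

Step 5. Reductive elimination of the allyl group onto C4a (decarboxylative allylation) or protonation of the palladium enolate may outrun β-hydride elimination. The fallback removes the ester reductively and introduces both unsaturations by quinone oxidation, setting out from 9 and coming back at 11. Pd(PPh3)4 (5 mol %) with morpholine in THF at rt should transfer the allyl group to the amine and leave cis-6,7-dimethoxy-4-oxo-3-(2,3,4-trimethoxyphenyl)-4a,5,8,8a-tetrahydro-4H-chromene-4a-carboxylic acid F3. This β-keto acid should lose carbon dioxide in the flask to give cis-6,7-dimethoxy-3-(2,3,4-trimethoxyphenyl)-4a,5,8,8a-tetrahydro-4H-chromen-4-one F4; either ring-fusion epimer would serve. DDQ (2.2 equiv) in dioxane at 80 °C should then dehydrogenate ring A twice to 11.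

Step 3. The second aminomethylenation, at the benzylic methylene next to an ortho-methoxy aryl group, may stall, and prolonged heating may exchange or cleave the allyl ester. The fallback builds the two ring CH carbons one at a time under milder conditions, setting out from 4 and coming back at 7. Acetal 5 (1.1 equiv) in PhMe at rt should react only at the doubly activated methylene and give prop-2-enyl 2-[(dimethylamino)methylidene]-3-oxo-4-(2,3,4-trimethoxyphenyl)butanoate F5. Deprotonation of the benzylic position with LiN(SiMe3)2 (2.2 equiv) in THF at −78 °C and Claisen condensation with ethyl formate should give, after quench, prop-2-enyl 2-[(dimethylamino)methylidene]-5-hydroxy-3-oxo-4-(2,3,4-trimethoxyphenyl)pent-4-enoate F6. On acidification with aq. HCl, F6 should cyclise with loss of dimethylamine to 7.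

**Further compounds**

F1 | step 4 | 1-(2-hydroxy-4,5-dimethoxyphenyl)-2-(2,3,4-trimethoxyphenyl)ethan-1-one | COc1cc(O)c(C(=O)Cc2ccc(OC)c(OC)c2OC)cc1OC
F2 | step 4 | 3-(dimethylamino)-1-(2-hydroxy-4,5-dimethoxyphenyl)-2-(2,3,4-trimethoxyphenyl)prop-2-en-1-one (geometry not defined) | COc1cc(O)c(C(=O)C(=CN(C)C)c2ccc(OC)c(OC)c2OC)cc1OC
F3 | step 5 | cis-6,7-dimethoxy-4-oxo-3-(2,3,4-trimethoxyphenyl)-4a,5,8,8a-tetrahydro-4H-chromene-4a-carboxylic acid (racemic, one enantiomer drawn) | OC(=O)[C@]12CC(OC)=C(OC)C[C@H]1OC=C(c1ccc(OC)c(OC)c1OC)C2=O
F4 | step 5 | cis-6,7-dimethoxy-3-(2,3,4-trimethoxyphenyl)-4a,5,8,8a-tetrahydro-4H-chromen-4-one (racemic, one enantiomer drawn) | COC1=C(OC)C[C@H]2OC=C(c3ccc(OC)c(OC)c3OC)C(=O)[C@H]2C1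
F5 | step 3 | prop-2-enyl 2-[(dimethylamino)methylidene]-3-oxo-4-(2,3,4-trimethoxyphenyl)butanoate (geometry not defined) | C=CCOC(=O)C(=CN(C)C)C(=O)Cc1ccc(OC)c(OC)c1OC
F6 | step 3 | prop-2-enyl 2-[(dimethylamino)methylidene]-5-hydroxy-3-oxo-4-(2,3,4-trimethoxyphenyl)pent-4-enoate (geometry not defined) | C=CCOC(=O)C(=CN(C)C)C(=O)C(=CO)c1ccc(OC)c(OC)c1OC
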